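Ring B (C5–C10, labdane numbering) is disconnected at C5–C6 and C7–C8, which removes the two-carbon unit C6–C7 and leaves a trimethylcyclohexanone (ring A, C5 ketone) carrying the complete C9 branch. The key step is a Michael–Wittig annulation: the ester enolate at C8 adds to vinyltriphenylphosphonium bromide and the ylide formed at C6 olefinates the C5 ketone, closing ring B in one operation. It exploits the 1,4-relation between C8 (α to the C17 carboxyl) and C5 (non-enolisable, between quaternary C4 and C10). The precursor is a δ-keto ester whose C9 and C10 centres come from an organocatalytic Mukaiyama–Michael addition; C13 comes from (S)-citronellol. Hydrogen-atom-transfer hydrogenation then sets C5 and selenoxide elimination installs C7=C8.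

Key step: step 6

Remark (numbering): labdane numbering is used for all intermediates: ring A = C1–C5 and C10, ring B = C5–C10, C17 = carboxyl carbon on C8, C11–C16 = side chain on C9, C20 = methyl on C10.

Remark (assumption): the (2R,5R) enantiomer of the imidazolidinone in step 4 is chosen from the usual shielding model of its iminium ions; if the sense of induction proved opposite, the (2S,5S) enantiomer would be used.

Step 1
Reactants: 1 (S)-citronellol
Product: 2 tert-butyl{[(3S)-3,7-dimethyloct-6-en-1-yl]oxy}dimethylsilane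
Conditions: TBSCl, imidazole, DMF, 0 °C → rt
Reagents that add atoms: tert-butyldimethylsilyl chloride, CC(C)(C)[Si](C)(C)Cl
Why: Imidazole-promoted silyl ether formation masks the C15 hydroxyl for the later basic and oxidative steps and leaves the C13 stereocentre of citronellol untouched.

Step 2
Reactants: 2 silyl ether of (S)-citronellol; 3 (E)-but-2-enal
Product: 4 (2E,6S)-8-[(tert-butyldimethylsilyl)oxy]-6-methyloct-2-enal
Conditions: 3 (5 equiv), second-generation Hoveyda–Grubbs catalyst RuCl2(H2IMes)(=CH-C6H4-2-O-i-Pr) (5 mol %), CH2Cl2, 40 °C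
Reagents that add atoms: none
Why: Olefin cross-metathesis of the isopropylidene terminus with an excess of the electron-poor partner should give the E enal with loss of 2-methylbut-2-ene, the aldehyde-bearing carbon pair becoming C8 and C17 and the former C6 of citronellol becoming C9.

Step 3
Reactants: 5 2,2,6-trimethylcyclohexanone
Product: 6 trimethyl[(2,6,6-trimethylcyclohex-1-en-1-yl)oxy]silane
Conditions: Me3SiOTf, Et3N, CH2Cl2, 0 °C → rt
Reagents that add atoms: trimethylsilyl trifluoromethanesulfonate, C[Si](C)(C)OS(=O)(=O)C(F)(F)F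
Why: Silyl enol ether formation can run only towards the methyl-bearing α-carbon because the other α-carbon is quaternary, so a single tetrasubstituted enol silane results.

Step 4
Reactants: 4 silyloxy enal; 6 enol silane of ring A
Product: 7 (3S,6S)-8-[(tert-butyldimethylsilyl)oxy]-6-methyl-3-[(1R)-1,3,3-trimethyl-2-oxocyclohexyl]octanal
Conditions: (2R,5R)-5-benzyl-2-tert-butyl-3-methylimidazolidin-4-one (20 mol %), 2,4-dinitrobenzoic acid (20 mol %), 6 (2 equiv), H2O (2 equiv), CH2Cl2, −40 → −20 °C
Reagents that add atoms: none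
Why: Organocatalytic Mukaiyama–Michael addition through the E iminium ion of 4, in which the benzyl group of the catalyst shields one face of C9 so that 6 adds to the open face, while a synclinal open transition state that places the chain next to the ring methyl (the cis preference known for Michael additions of 2-methylcyclohexanone enol derivatives to E β-alkyl acceptors) should set C10 relative to C9.

Step 5
Reactants: 7 δ-keto aldehyde
Product: 8 methyl (3S,6S)-8-[(tert-butyldimethylsilyl)oxy]-6-methyl-3-[(1R)-1,3,3-trimethyl-2-oxocyclohexyl]octanoate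
Conditions: I2, KOH, MeOH, 0 °C
Reagents that add atoms: methanol, CO
Why: Hypoiodite oxidation of the methyl hemiacetal (oxidative esterification) should convert the aldehyde directly into the methyl ester, while the ketone has no α-hydrogen and no stereocentre is enolisable.

Step 6
Reactants: 8 δ-keto ester; 9 triphenyl(vinyl)phosphonium bromide
Product: 12 methyl (13S)-15-[(tert-butyldimethylsilyl)oxy]labd-5-en-17-oate with 9α-H and 10β-methyl as a mixture of C8 epimers, via potassium ester enolate 10 (not isolated), via phosphorus ylide 11 (not isolated)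
Conditions: KN(SiMe3)2, THF, −78 °C; 9 (1.2 equiv), THF–DMPU, −78 °C → rt; then PhMe, 110 °C
Reagents that add atoms: none
Why: KN(SiMe3)2 can deprotonate only C8, because the C5 carbonyl lies between the quaternary C4 and C10 and has no α-hydrogen; the enolate adds in Michael fashion to the terminal carbon of the vinylphosphonium salt (C7–C8 bond) and thereby creates the non-stabilised ylide at C6. The ylide then adds to the C5 carbonyl within the same molecule and the oxaphosphetane collapses to the C5=C6 olefin, so ring B is closed by a 6-exo-trig attack of C6 on C5 followed by loss of Ph3PO. The closest known reaction type is the Michael–Wittig annulation of keto-enolates with vinyltriphenylphosphonium bromide to cycloalkenes, and ketones flanked by two quaternary carbons (fenchone type) are known to undergo Wittig methylenation on heating. C9, C10 and C13 are not touched; C8 forms as an epimer mixture, which does not matter because C8 becomes trigonal in step 8. The step needs the ylide to choose the hindered ketone over the ester, which the six-membered (against four-membered) closure and heating of the potassium ylide should secure. The new olefin can only lie at C5=C6, the position from which step 7 sets the trans ring fusion.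

Step 7
Reactants: 12 labd-5-ene ester
Product: 13 methyl (13S)-15-[(tert-butyldimethylsilyl)oxy]-5α-labdan-17-oate (5α-H, 9α-H, 10β-methyl, C8 epimers)
Conditions: Mn(dpm)3 (10 mol %), PhSiH3, t-BuOOH, i-PrOH, rt
Reagents that add atoms: none
Why: Metal-hydride hydrogen-atom-transfer hydrogenation, in which a manganese hydride delivers a hydrogen atom to C6 and the resulting tertiary C5 radical takes up hydrogen from the α face, anti to the axial methyl groups on C10 and C4, to give the thermodynamically preferred trans ring fusion even at this hindered olefin.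

Step 8
Reactants: 13 saturated ester
Product: 15 methyl (5S,9R,10S,13S)-15-[(tert-butyldimethylsilyl)oxy]labd-7-en-17-oate, via C8 phenylselenide 14 (not isolated)
Conditions: LiN(i-Pr)2, THF–DMPU, −78 → 0 °C; PhSeBr, −78 °C; then H2O2, pyridine, CH2Cl2, 0 °C → rt
Reagents that add atoms: none
Why: α-Selenenylation of the ester enolate followed by selenoxide syn-elimination, in which PhSe should enter from the less hindered α face and the elimination should run towards C7 because eclipsing towards C9–H would press the ester against C11 and the quaternary C10, giving the conjugated C7=C8 ester without touching C5, C9, C10 or C13.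

Step 9
Reactants: 15 conjugated methyl ester
Product: 17 (5S,9R,10S,13S)-15-hydroxylabd-7-en-17-oic acid, via potassium carboxylate 16 (not isolated)
Conditions: KOH, MeOH–H2O, 70 °C; then aq. HCl (2 M), THF, rt
Reagents that add atoms: potassium hydroxide, [K+].[OH-]
Why: Saponification of the methyl ester followed by acid cleavage of the primary silyl ether in the same flask should free the acid and the C15 hydroxyl, and C9–H is not acidic in its cross-conjugated position, so no epimerisation is expected.

Step 10
Reactants: 17 hydroxy acid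
Product: 18 (5S,9R,10S,13S)-15-(acetyloxy)labd-7-en-17-oic acid
Conditions: Ac2O, pyridine, DMAP (cat.), CH2Cl2, 0 °C → rt; aq. NaHCO3 work-up, then acidification
Reagents that add atoms: acetic anhydride, CC(=O)OC(C)=O
Why: Nucleophile-catalysed acetylation acylates the primary alcohol, and any mixed anhydride formed at the carboxyl group is hydrolysed in the bicarbonate work-up, leaving the free acid.

Compound list
1 | (S)-citronellol, (3S)-3,7-dimethyloct-6-en-1-ol | OCC[C@@H](C)CCC=C(C)C | starting material
2 | tert-butyl{[(3S)-3,7-dimethyloct-6-en-1-yl]oxy}dimethylsilane | CC(C)(C)[Si](C)(C)OCC[C@@H](C)CCC=C(C)C | intermediate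
3 | (E)-but-2-enal (crotonaldehyde) | C/C=C/C=O | starting material
4 | (2E,6S)-8-[(tert-butyldimethylsilyl)oxy]-6-methyloct-2-enal | CC(C)(C)[Si](C)(C)OCC[C@@H](C)CC/C=C/C=O | intermediate
5 | 2,2,6-trimethylcyclohexanone (racemic, stereocentre lost in step 3) | CC1CCCC(C)(C)C1=O | starting material
6 | trimethyl[(2,6,6-trimethylcyclohex-1-en-1-yl)oxy]silane | CC1=C(O[Si](C)(C)C)C(C)(C)CCC1 | intermediate
7 | (3S,6S)-8-[(tert-butyldimethylsilyl)oxy]-6-methyl-3-[(1R)-1,3,3-trimethyl-2-oxocyclohexyl]octanal | CC(C)(C)[Si](C)(C)OCC[C@@H](C)CC[C@@H](CC=O)[C@@]1(C)CCCC(C)(C)C1=O | intermediate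
8 | methyl (3S,6S)-8-[(tert-butyldimethylsilyl)oxy]-6-methyl-3-[(1R)-1,3,3-trimethyl-2-oxocyclohexyl]octanoate | CC(C)(C)[Si](C)(C)OCC[C@@H](C)CC[C@@H](CC(=O)OC)[C@@]1(C)CCCC(C)(C)C1=O | intermediate
9 | triphenyl(vinyl)phosphonium bromide | C=C[P+](c1ccccc1)(c1ccccc1)c1ccccc1.[Br-] | starting material
10 | potassium enolate of 8 (enolate carbon = C8) | CC(C)(C)[Si](C)(C)OCC[C@@H](C)CC[C@@H](C=C([O-])OC)[C@@]1(C)CCCC(C)(C)C1=O.[K+] | intermediate
11 | phosphorus ylide: 8 carrying a 2-(triphenylphosphoranylidene)ethyl group on C8 (C8 epimers) | CC(C)(C)[Si](C)(C)OCC[C@@H](C)CC[C@@H](C(CC=P(c1ccccc1)(c1ccccc1)c1ccccc1)C(=O)OC)[C@@]2(C)CCCC(C)(C)C2=O | intermediate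
12 | methyl (13S)-15-[(tert-butyldimethylsilyl)oxy]labd-5-en-17-oate (9α-H, 10β-methyl, C8 epimers) | CC(C)(C)[Si](C)(C)OCC[C@@H](C)CC[C@H]1C(C(=O)OC)CC=C2C(C)(C)CCC[C@]12C | intermediate
13 | methyl (13S)-15-[(tert-butyldimethylsilyl)oxy]-5α-labdan-17-oate (5α-H, 9α-H, 10β-methyl, C8 epimers) | CC(C)(C)[Si](C)(C)OCC[C@@H](C)CC[C@H]1C(C(=O)OC)CC[C@H]2C(C)(C)CCC[C@]12C | intermediate
14 | methyl (13S)-15-[(tert-butyldimethylsilyl)oxy]-8-(phenylselanyl)-5α-labdan-17-oate | CC(C)(C)[Si](C)(C)OCC[C@@H](C)CC[C@H]1C([Se]c3ccccc3)(C(=O)OC)CC[C@H]2C(C)(C)CCC[C@]12C | intermediate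
15 | methyl (5S,9R,10S,13S)-15-[(tert-butyldimethylsilyl)oxy]labd-7-en-17-oate | CC(C)(C)[Si](C)(C)OCC[C@@H](C)CC[C@H]1C(C(=O)OC)=CC[C@H]2C(C)(C)CCC[C@]12C | intermediate
16 | potassium (5S,9R,10S,13S)-15-[(tert-butyldimethylsilyl)oxy]labd-7-en-17-oate | CC(C)(C)[Si](C)(C)OCC[C@@H](C)CC[C@H]1C(C(=O)[O-])=CC[C@H]2C(C)(C)CCC[C@]12C.[K+] | intermediate
17 | (5S,9R,10S,13S)-15-hydroxylabd-7-en-17-oic acid | OCC[C@@H](C)CC[C@H]1C(C(=O)O)=CC[C@H]2C(C)(C)CCC[C@]12C | intermediate
18 | (5S,9R,10S,13S)-15-(acetyloxy)labd-7-en-17-oic acid | CC(=O)OCC[C@@H](C)CC[C@H]1C(C(=O)O)=CC[C@H]2C(C)(C)CCC[C@]12C | target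

Total step count: 10.
Longest linear sequence: 9 steps (1 → 2 → 4 → 7 → 8 → 12 → 13 → 15 → 17 → 18); step 3 is a one-step side branch.

Steps most likely to fail

Step 6. The non-stabilised ylide may fail to add to the C5 carbonyl, which is shielded by two quaternary carbons, so that proton transfer and decomposition of the ylide outrun ring closure. The fallback sets out from 8 and comes back at 12. Alkylation of the potassium enolate of 8 with 2-chloroethyl trifluoromethanesulfonate should give the 2-chloroethyl keto ester F1. Halide exchange (NaI, acetone, reflux) gives the 2-iodoethyl keto ester F2. A Barbier cyclisation with SmI2 in THF–HMPA onto the C5 ketone gives the ring-fusion tertiary alcohol F3. Dehydration (SOCl2, pyridine), which can only run towards C6, returns 12.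

Step 4. The hindered tetrasubstituted enol silane may be hydrolysed faster than it adds to the iminium ion, or facial selectivity at C10 may be poor, giving low diastereoselectivity. The fallback sets out from 2 and 6 and comes back at 7. Cross-metathesis of 2 with (Z)-but-2-ene-1,4-diyl dimethyl dicarbonate gives the E allylic methyl carbonate F7. A branched-selective allylic alkylation of 6 ([Ir(cod)Cl]2, chiral phosphoramidite, CsF, ZnF2, THF) gives the vinyl ketone F8 with both stereocentres set by the catalyst. Hydroboration–oxidation (9-BBN, then NaOH/H2O2) gives the primary alcohol F9, and Dess–Martin oxidation gives 7.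

Step 8. Enolisation at the hindered C8 may be incomplete, and the syn-elimination may lose regioselectivity by abstracting C9–H instead of C7–H. The fallback sets out from 12 and comes back at 15. Allylic oxidation of 12 at C7 (CrO3, 3,5-dimethylpyrazole, CH2Cl2, −20 °C) gives the 7-oxo-5-ene ester F4. Hydrogenation from the α face (H2, Pd/C, EtOAc) gives the trans-fused 7-oxo ester F5. Reduction with NaBH4 gives the 7-hydroxy ester F6. Mesylation and DBU-induced E1cB elimination, possible only across C7–C8, give 15.

Further compounds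
F1 | step 6 | methyl (3S,6S)-8-[(tert-butyldimethylsilyl)oxy]-2-(2-chloroethyl)-6-methyl-3-[(1R)-1,3,3-trimethyl-2-oxocyclohexyl]octanoate (C2 epimers) | CC(C)(C)[Si](C)(C)OCC[C@@H](C)CC[C@@H](C(CCCl)C(=O)OC)[C@@]1(C)CCCC(C)(C)C1=O
F2 | step 6 | methyl (3S,6S)-8-[(tert-butyldimethylsilyl)oxy]-2-(2-iodoethyl)-6-methyl-3-[(1R)-1,3,3-trimethyl-2-oxocyclohexyl]octanoate (C2 epimers) | CC(C)(C)[Si](C)(C)OCC[C@@H](C)CC[C@@H](C(CCI)C(=O)OC)[C@@]1(C)CCCC(C)(C)C1=O
F3 | step 6 | methyl (13S)-15-[(tert-butyldimethylsilyl)oxy]-5-hydroxylabdan-17-oate (9α-H, 10β-methyl) | CC(C)(C)[Si](C)(C)OCC[C@@H](C)CC[C@H]1C(C(=O)OC)CCC2(O)C(C)(C)CCC[C@]12C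
F4 | step 8 | methyl (13S)-15-[(tert-butyldimethylsilyl)oxy]-7-oxolabd-5-en-17-oate | CC(C)(C)[Si](C)(C)OCC[C@@H](C)CC[C@H]1C(C(=O)OC)C(=O)C=C2C(C)(C)CCC[C@]12C
F5 | step 8 | methyl (13S)-15-[(tert-butyldimethylsilyl)oxy]-7-oxo-5α-labdan-17-oate | CC(C)(C)[Si](C)(C)OCC[C@@H](C)CC[C@H]1C(C(=O)OC)C(=O)C[C@H]2C(C)(C)CCC[C@]12C
F6 | step 8 | methyl (13S)-15-[(tert-butyldimethylsilyl)oxy]-7-hydroxy-5α-labdan-17-oate | CC(C)(C)[Si](C)(C)OCC[C@@H](C)CC[C@H]1C(C(=O)OC)C(O)C[C@H]2C(C)(C)CCC[C@]12C
F7 | step 4 | (2E,6S)-8-[(tert-butyldimethylsilyl)oxy]-6-methyloct-2-en-1-yl methyl carbonate | CC(C)(C)[Si](C)(C)OCC[C@@H](C)CC/C=C/COC(=O)OC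
F8 | step 4 | (6R)-6-[(3S,6S)-8-[(tert-butyldimethylsilyl)oxy]-6-methyloct-1-en-3-yl]-2,2,6-trimethylcyclohexanone | CC(C)(C)[Si](C)(C)OCC[C@@H](C)CC[C@@H](C=C)[C@@]1(C)CCCC(C)(C)C1=O
F9 | step 4 | (6R)-6-[(3S,6S)-8-[(tert-butyldimethylsilyl)oxy]-1-hydroxy-6-methyloctan-3-yl]-2,2,6-trimethylcyclohexanone | CC(C)(C)[Si](C)(C)OCC[C@@H](C)CC[C@@H](CCO)[C@@]1(C)CCCC(C)(C)C1=O
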